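In a one-step world, with its constant k held, the fraction of G left falls as exp(−kt) whatever was charged, so halving G moves nothing. This flask looks nearly the same as alpha: Z and D stand as there and G is halved. But E is charged as mol% of G, so E charged falls with it, from 0.132 mM to 0.0660 mM.

| flask | G | Z | E | D | remark | time |
|---|---|---|---|---|---|---|
| alpha | 66 mM | 1.8 mM (held) | 0.2 mol% | 0.21 mM | run made earlier |  |
| flask | 33 mM | 1.8 mM (held) | 0.2 mol% | 0.21 mM |  | 5.0 h |

- alpha (time / min: J / %): 1.50: 4; 5.00: 5; 8.00: 13; 12.0: 17; 20.0: 25; 25.0: 31; 30.0: 35

(each reading ± 1.5 percentage points)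

- how much J there is at 5.0 h, in percent of the G charged
- concentration of Q in solution at 5.0 h, in percent of saturation

- at the start none of Z is in solution
- Q is what Z becomes in solution
- no earlier run changes the charge of E; that part of a forecast is a guess

With Q and E frozen, the loss of G is pseudo-first-order. The last alpha reading gives, with its scatter:

k = ln(charged/left)/t = 0.0144 /min

κ = k/E charged = 0.109 /mM/min

κ, the constant per mM of E charged, is the quantity to carry. The exponent κ·E·t is 0.431 for alpha and 2.15 for this flask, so the two end apart:

G left = exp(−κ·E·t) = 11.6%, J = 88.4%

By the reckoning, alpha starts by consuming G at 0.948 mM/min and this flask at 0.237 mM/min, which asks less of Z. So Q may stand nearer saturation in this flask than in alpha, and my estimate leans above its own figure.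

The forecast gives 88% of J and Q at 98% of saturation, with this caution: “The E dependence is a guess, so the range stays wide.”

The flask gives 96.5% of J and Q at 99.0% of saturation.

    Z ⇌ Q, rate k1*(csat - [Q]) (kL = 0.0130 /s)
    G + Q + E → E + J (k = 4900 /M²/s)
    E + D ⇌ X (K = 12000 /M, k = 6.50 /M/s)

Read the same way, the flask's 3.5% of G left gives 0.169 /mM/min, which is 1.55 times the κ read from alpha. In this flask E stands at 35.8% of its charge after 0.500 h and 33.4% after 5.00 h. The neighbouring flask has 20 mM of G, so 0.0400 mM of E is charged, with D unchanged. The flask's κ then gives exp(−κ·E·t) = 13.1% of G left, so 86.9% of J. The neighbouring flask ends with 86.4% of J.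

Readings and results are simulated from invented constants; noise was put on by code.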